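Assumption: the carbocycle atoms are labelled C1–C14 in the order of the target SMILES (C1 carries CO2Me, C7 is the lactone O–CH, C8 the lactone β-carbon, C10 carries OAc). CIP analysis of the SMILES gives 7S,10S, with C1=C2 Z (ester cis to C3), C5=C6 E and C11=C12 E.

## Retrosynthetic overview

1. The last step makes the C7–C8 bond, the 14-membered carbocycle and then the butenolide in one flask: a β-metallated enoate carbon (C8 as donor) adds to the C7 enal of an open-chain precursor.
2. The vinyl triflate donor comes from a β-keto ester; C9–C10 comes from a catalytic asymmetric vinylogous Mukaiyama aldol on a C10 enal (sets 10S), itself made by SeO2 oxidation of a prenyl terminus.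
3. C1=C2 (Z, bearing CO2Me) comes from a Still–Gennari olefination of a C2–C7 aldehyde (geranyl acetate, ozonolysis) with an α-homoprenyl phosphonoacetate (C1, C11–C14).
4. Ring order: no ring until the end; the carbocycle closes first and the lactone immediately after.

## Route

Step 1
Reactants: 1 geranyl acetate
Product: 3 (2E)-3-methyl-6-oxohex-2-en-1-yl acetate, via secondary ozonide 2 (not isolated)
Conditions: O3 (1.0 equiv, Sudan Red 7B endpoint), CH2Cl2, −78 °C; then Me2S, −78 °C → rt
Reagents that add atoms: ozone, [O-][O+]=O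
Why: Chemoselective ozonolysis, in which the distal trisubstituted alkene is far more electron-rich than the alkene deactivated by the allylic acetoxy group, so one equivalent of ozone cleaves only the former and the E alkene is kept.

Step 2
Reactants: 4 methyl 2-[bis(2,2,2-trifluoroethoxy)phosphoryl]acetate; 5 homoprenyl bromide (5-bromo-2-methylpent-2-ene)
Product: 6 methyl 2-[bis(2,2,2-trifluoroethoxy)phosphoryl]-6-methylhept-5-enoate (racemic)
Conditions: NaH, DMF, 0 °C; then 5, NaI (0.1 equiv), 55 °C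
Reagents that add atoms: none
Why: SN2 C-alkylation of the stabilised, weakly basic phosphonoacetate anion with a primary bromide activated in situ as the iodide (Finkelstein); the new centre is racemic and is destroyed in step 3.

Step 3
Reactants: 6 methyl 2-[bis(2,2,2-trifluoroethoxy)phosphoryl]-6-methylhept-5-enoate; 3 (2E)-3-methyl-6-oxohex-2-en-1-yl acetate
Product: 7 methyl (2Z,6E)-8-acetoxy-6-methyl-2-(4-methylpent-3-en-1-yl)octa-2,6-dienoate
Conditions: KN(SiMe3)2, 18-crown-6, THF, −78 °C; then 3, −78 °C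
Reagents that add atoms: none
Why: Still–Gennari olefination, in which the electron-poor trifluoroethyl phosphonate with a crown-separated potassium ion eliminates fast from the kinetic adduct and so places the ester cis to the new C3 chain (2Z).

Step 4
Reactants: 7 methyl (2Z,6E)-8-acetoxy-6-methyl-2-(4-methylpent-3-en-1-yl)octa-2,6-dienoate
Product: 9 methyl (2Z,6E)-8-acetoxy-6-methyl-2-[(3E)-4-methyl-5-oxopent-3-en-1-yl]octa-2,6-dienoate, via allylic alcohol 8 (not isolated)
Conditions: SeO2 (0.3 equiv), t-BuOOH (3 equiv), salicylic acid (0.1 equiv), CH2Cl2, rt; then MnO2, CH2Cl2, rt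
Reagents that add atoms: selenium dioxide, O=[Se]=O; tert-butyl hydroperoxide, CC(C)(C)OO
Why: SeO2 allylic oxidation (ene reaction then [2,3]-sigmatropic shift) attacks only the E-methyl group of the one electron-rich alkene (the enoate and the acetoxy-deactivated alkene are inert), and MnO2 converges the alcohol/aldehyde mixture on the E-enal.

Step 5
Reactants: 9 methyl (2Z,6E)-8-acetoxy-6-methyl-2-[(3E)-4-methyl-5-oxopent-3-en-1-yl]octa-2,6-dienoate; 10 Chan's diene (1-methoxy-1,3-bis(trimethylsilyloxy)buta-1,3-diene)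
Product: 12 methyl (5S,6E,10Z,14E)-16-acetoxy-5-hydroxy-10-(methoxycarbonyl)-6,14-dimethyl-3-oxohexadeca-6,10,14-trienoate, via bis-silyl aldol adduct 11 (not isolated)
Conditions: Ti(OiPr)4 (10 mol %), (S)-BINOL (10 mol %), 4 Å MS, THF, −78 °C → rt; then PPTS, MeOH, 0 °C
Reagents that add atoms: none
Why: Catalytic asymmetric vinylogous Mukaiyama aldol, in which the titanium–BINOL complex binds the enal and the diene terminus attacks its Si face (the facial sense known for the S ligand in titanium–BINOL allylations and aldols), setting C10 (C5 of the chain) as S before mild methanolysis removes the silyl groups.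

Step 6
Reactants: 12 methyl (5S,6E,10Z,14E)-16-acetoxy-5-hydroxy-10-(methoxycarbonyl)-6,14-dimethyl-3-oxohexadeca-6,10,14-trienoate
Product: 13 methyl (2RS,5S,6E,10Z,14E)-16-acetoxy-5-hydroxy-10-(methoxycarbonyl)-2,6,14-trimethyl-3-oxohexadeca-6,10,14-trienoate
Conditions: K2CO3 (1.5 equiv), MeI (1.1 equiv), acetone, rt
Reagents that add atoms: iodomethane, CI
Why: C-alkylation of the β-keto ester enolate, the only site K2CO3 deprotonates; the new α-centre is an epimer mixture that becomes sp2 in step 7.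

Step 7
Reactants: 13 methyl (2RS,5S,6E,10Z,14E)-16-acetoxy-5-hydroxy-10-(methoxycarbonyl)-2,6,14-trimethyl-3-oxohexadeca-6,10,14-trienoate
Product: 14 methyl (2Z,5S,6E,10Z,14E)-16-acetoxy-5-hydroxy-10-(methoxycarbonyl)-2,6,14-trimethyl-3-(trifluoromethylsulfonyloxy)hexadeca-2,6,10,14-tetraenoate
Conditions: NaH (1.05 equiv), THF, 0 °C; then PhNTf2, 0 °C → rt
Reagents that add atoms: N-phenylbis(trifluoromethanesulfonimide), O=S(=O)(N(c1ccccc1)S(=O)(=O)C(F)(F)F)C(F)(F)F
Why: O-sulfonylation of the chelated sodium enolate, in which sodium bridges the enolate oxygen and the ester carbonyl so that OTf ends up cis to CO2Me (2Z); PhNTf2 leaves the neutral secondary alcohol alone, and the Z geometry keeps that alcohol from lactonising.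

Step 8
Reactants: 14 methyl (2Z,5S,6E,10Z,14E)-16-acetoxy-5-hydroxy-10-(methoxycarbonyl)-2,6,14-trimethyl-3-(trifluoromethylsulfonyloxy)hexadeca-2,6,10,14-tetraenoate
Product: 15 methyl (2Z,5S,6E,10Z,14E)-5,16-diacetoxy-10-(methoxycarbonyl)-2,6,14-trimethyl-3-(trifluoromethylsulfonyloxy)hexadeca-2,6,10,14-tetraenoate
Conditions: Ac2O, pyridine, DMAP (cat.), CH2Cl2, 0 °C
Reagents that add atoms: acetic anhydride, CC(=O)OC(C)=O
Why: DMAP-catalysed acylation of the secondary allylic alcohol with retention (the C–O bond is not broken); acetylating only after the ketone is masked as the triflate avoids β-elimination of a β-acetoxy ketone.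

Step 9
Reactants: 15 methyl (2Z,5S,6E,10Z,14E)-5,16-diacetoxy-10-(methoxycarbonyl)-2,6,14-trimethyl-3-(trifluoromethylsulfonyloxy)hexadeca-2,6,10,14-tetraenoate
Product: 16 methyl (2Z,5S,6E,10Z,14E)-5-acetoxy-16-hydroxy-10-(methoxycarbonyl)-2,6,14-trimethyl-3-(trifluoromethylsulfonyloxy)hexadeca-2,6,10,14-tetraenoate
Conditions: immobilised Candida antarctica lipase B, n-BuOH (5 equiv), MTBE, 35 °C
Reagents that add atoms: none
Why: Lipase-catalysed transesterification, in which the enzyme accepts the unhindered primary (geranyl-type) acetate but not the secondary acetate flanked by two large groups or the hindered conjugated methyl esters, under neutral conditions that spare the vinyl triflate.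

Step 10
Reactants: 16 methyl (2Z,5S,6E,10Z,14E)-5-acetoxy-16-hydroxy-10-(methoxycarbonyl)-2,6,14-trimethyl-3-(trifluoromethylsulfonyloxy)hexadeca-2,6,10,14-tetraenoate
Product: 17 methyl (2Z,5S,6E,10Z,14E)-5-acetoxy-10-(methoxycarbonyl)-2,6,14-trimethyl-16-oxo-3-(trifluoromethylsulfonyloxy)hexadeca-2,6,10,14-tetraenoate
Conditions: MnO2 (20 equiv), CH2Cl2, rt
Reagents that add atoms: none
Why: MnO2 oxidation of the only free (primary allylic) alcohol to the enal under neutral conditions, without E/Z isomerisation.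

Step 11
Reactants: 17 methyl (2Z,5S,6E,10Z,14E)-5-acetoxy-10-(methoxycarbonyl)-2,6,14-trimethyl-16-oxo-3-(trifluoromethylsulfonyloxy)hexadeca-2,6,10,14-tetraenoate
Product: 19 target lactone 16-oxosarcoglaucol acetate, via macrocyclic hydroxy diester 18 (not isolated)
Conditions: CrCl2 (10 equiv), NiCl2 (0.2 equiv), DMSO/THF (3:1), rt, syringe-pump addition of 17 over 12 h, final 2 mM
Reagents that add atoms: none
Why: Nozaki–Hiyama–Kishi macrocyclisation/lactonisation: zerovalent nickel inserts into the vinyl C–OTf bond and transmetalation to trivalent chromium gives a β-chromio enoate, a β-acylvinyl anion (sp2 homoenolate) in which the normally electrophilic enoate β-carbon C8 is the donor, which adds 1,2 to the electrophilic aldehyde carbon C7 to close the 14-membered ring, after which the chromium alkoxide held cis to CO2Me closes the butenolide with loss of methoxide; C7 is set by substrate control from C10 (A(1,3) strain against the α-methyl fixes the C9–C10 rotamer, the acetoxy group stays outside the forming ring, and Re-face attack on the enal gives 7S), and this induction is hoped for, not secured.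

## Compound list

1 | geranyl acetate, (2E)-3,7-dimethylocta-2,6-dien-1-yl acetate | CC(=O)OC/C=C(\C)CCC=C(C)C | starting material
2 | secondary ozonide, (2E)-5-(5,5-dimethyl-1,2,4-trioxolan-3-yl)-3-methylpent-2-en-1-yl acetate (racemic at the ring carbon) | CC(=O)OC/C=C(\C)CCC1OOC(C)(C)O1 | intermediate (not isolated)
3 | (2E)-3-methyl-6-oxohex-2-en-1-yl acetate | CC(=O)OC/C=C(\C)CCC=O | intermediate
4 | methyl 2-[bis(2,2,2-trifluoroethoxy)phosphoryl]acetate | COC(=O)CP(=O)(OCC(F)(F)F)OCC(F)(F)F | starting material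
5 | homoprenyl bromide, 5-bromo-2-methylpent-2-ene | CC(C)=CCCBr | starting material
6 | methyl 2-[bis(2,2,2-trifluoroethoxy)phosphoryl]-6-methylhept-5-enoate (racemic) | COC(=O)C(CCC=C(C)C)P(=O)(OCC(F)(F)F)OCC(F)(F)F | intermediate
7 | methyl (2Z,6E)-8-acetoxy-6-methyl-2-(4-methylpent-3-en-1-yl)octa-2,6-dienoate | CC(C)=CCC/C(C(=O)OC)=C/CC/C(C)=C/COC(C)=O | intermediate
8 | allylic alcohol, methyl (2Z,6E)-8-acetoxy-2-[(3E)-5-hydroxy-4-methylpent-3-en-1-yl]-6-methylocta-2,6-dienoate | OC/C(C)=C/CC/C(C(=O)OC)=C/CC/C(C)=C/COC(C)=O | intermediate (not isolated)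
9 | methyl (2Z,6E)-8-acetoxy-6-methyl-2-[(3E)-4-methyl-5-oxopent-3-en-1-yl]octa-2,6-dienoate | O=C/C(C)=C/CC/C(C(=O)OC)=C/CC/C(C)=C/COC(C)=O | intermediate
10 | Chan's diene, 1-methoxy-1,3-bis(trimethylsilyloxy)buta-1,3-diene (geometry of the ketene acetal immaterial) | COC(O[Si](C)(C)C)=CC(=C)O[Si](C)(C)C | starting material
11 | bis-silyl aldol adduct, methyl (5S,6E,10Z,14E)-16-acetoxy-10-(methoxycarbonyl)-6,14-dimethyl-3,5-bis(trimethylsilyloxy)hexadeca-2,6,10,14-tetraenoate (2-ene geometry not defined) | COC(=O)C=C(O[Si](C)(C)C)C[C@H](O[Si](C)(C)C)/C(C)=C/CC/C(C(=O)OC)=C/CC/C(C)=C/COC(C)=O | intermediate (not isolated)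
12 | methyl (5S,6E,10Z,14E)-16-acetoxy-5-hydroxy-10-(methoxycarbonyl)-6,14-dimethyl-3-oxohexadeca-6,10,14-trienoate | COC(=O)CC(=O)C[C@H](O)/C(C)=C/CC/C(C(=O)OC)=C/CC/C(C)=C/COC(C)=O | intermediate
13 | methyl (2RS,5S,6E,10Z,14E)-16-acetoxy-5-hydroxy-10-(methoxycarbonyl)-2,6,14-trimethyl-3-oxohexadeca-6,10,14-trienoate (C2 epimer mixture) | COC(=O)C(C)C(=O)C[C@H](O)/C(C)=C/CC/C(C(=O)OC)=C/CC/C(C)=C/COC(C)=O | intermediate
14 | methyl (2Z,5S,6E,10Z,14E)-16-acetoxy-5-hydroxy-10-(methoxycarbonyl)-2,6,14-trimethyl-3-(trifluoromethylsulfonyloxy)hexadeca-2,6,10,14-tetraenoate | COC(=O)/C(C)=C(\OS(=O)(=O)C(F)(F)F)C[C@H](O)/C(C)=C/CC/C(C(=O)OC)=C/CC/C(C)=C/COC(C)=O | intermediate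
15 | methyl (2Z,5S,6E,10Z,14E)-5,16-diacetoxy-10-(methoxycarbonyl)-2,6,14-trimethyl-3-(trifluoromethylsulfonyloxy)hexadeca-2,6,10,14-tetraenoate | COC(=O)/C(C)=C(\OS(=O)(=O)C(F)(F)F)C[C@H](OC(C)=O)/C(C)=C/CC/C(C(=O)OC)=C/CC/C(C)=C/COC(C)=O | intermediate
16 | methyl (2Z,5S,6E,10Z,14E)-5-acetoxy-16-hydroxy-10-(methoxycarbonyl)-2,6,14-trimethyl-3-(trifluoromethylsulfonyloxy)hexadeca-2,6,10,14-tetraenoate | COC(=O)/C(C)=C(\OS(=O)(=O)C(F)(F)F)C[C@H](OC(C)=O)/C(C)=C/CC/C(C(=O)OC)=C/CC/C(C)=C/CO | intermediate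
17 | methyl (2Z,5S,6E,10Z,14E)-5-acetoxy-10-(methoxycarbonyl)-2,6,14-trimethyl-16-oxo-3-(trifluoromethylsulfonyloxy)hexadeca-2,6,10,14-tetraenoate | COC(=O)/C(C)=C(\OS(=O)(=O)C(F)(F)F)C[C@H](OC(C)=O)/C(C)=C/CC/C(C(=O)OC)=C/CC/C(C)=C/C=O | intermediate
18 | macrocyclic hydroxy diester (formed as its chromium alkoxide, drawn as the free alcohol): 14-membered ring with 7S-OH, 10S-OAc, CO2Me on C1 and an exocyclic C8=C(CH3)CO2Me unit whose ester is cis to C7 | COC(=O)/C1=C\CC/C(C)=C/[C@H](O)/C(C[C@H](OC(C)=O)/C(C)=C/CC1)=C(/C)C(=O)OC | intermediate (not isolated)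
19 | 16-oxosarcoglaucol acetate (7S,10S) | COC(=O)/C1=C\CC/C(C)=C/[C@@H]2OC(=O)C(C)=C2C[C@H](OC(C)=O)/C(C)=C/CC1 | target

## Step count and risks

Total step count: 11. Longest linear sequence: 10 steps (steps 2–11 from 4 and 5, or steps 1 and 3–11 from 1).

Three steps most likely to fail:

Step 11 (ring closure and C7 configuration). The 1,4-induction from C10 is not secured, and the closure may give mainly the 7R lactone. Fallback: reset C7 after the ring is made instead of during C–C bond formation. The fallback sets out from 17, whose closure then delivers the C7 epimer of the target F1. Its acidic γ-proton is removed and the lactone is trapped (TBSOTf, Et3N, CH2Cl2, −78 °C) as the macrocyclic 2-silyloxyfuran F2, in which C7 is planar. Desilylative γ-protonation (Et3N·3HF, THF, −78 °C) from the less hindered outer face then sets C7 independently of the facial preference of the carbon–carbon bond formation; thermodynamic equilibration with DBU is the alternative. Remaining F1 is recycled, and the fallback comes back to the route at 19.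

Step 5 (enantioselectivity of the vinylogous aldol on an α-branched enal). Fallback: set C10 by reduction instead of by C–C bond formation. It sets out from 9, which is treated with the dianion of methyl 2-methyl-3-oxobutanoate (NaH then n-BuLi, THF, −78 °C) to give the racemic methylated hydroxy keto ester F3; this also makes step 6 unnecessary. Z-selective triflation as in step 7 gives the racemic hydroxy triflate F4, and Dess–Martin periodinane gives the enone F5. Reduction with (R)-2-methyl-CBS-oxazaborolidine/catecholborane (toluene, −78 °C, alkenyl as the large group) gives the 5S alcohol, and the fallback comes back to the route at 14.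

Step 9 (telling two acetates apart next to a vinyl triflate). Fallback: change the order so that no acetate has to be distinguished. It sets out from 14, which carries one acetate only and is deacetylated with the same lipase to the diol F6. The primary allylic alcohol alone is then oxidised with TEMPO (cat.)/PhI(OAc)2 (CH2Cl2, 0 °C) to the hydroxy enal F7, and acetylation (Ac2O, pyridine, 0 °C) brings the fallback back to the route at 17.

Further compounds

F1 | step 11 | C7 epimer of the target, (7R,10S)-16-oxosarcoglaucol acetate | COC(=O)/C1=C\CC/C(C)=C/[C@H]2OC(=O)C(C)=C2C[C@H](OC(C)=O)/C(C)=C/CC1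
F2 | step 11 | macrocyclic 2-(tert-butyldimethylsilyloxy)-3-methylfuran (C7 and C8 are furan carbons; 10S-OAc) | COC(=O)/C1=C\CC/C(C)=C/c2oc(O[Si](C)(C)C(C)(C)C)c(C)c2C[C@H](OC(C)=O)/C(C)=C/CC1
F3 | step 5 | methyl (6E,10Z,14E)-16-acetoxy-5-hydroxy-10-(methoxycarbonyl)-2,6,14-trimethyl-3-oxohexadeca-6,10,14-trienoate (racemic at C5) | COC(=O)C(C)C(=O)CC(O)/C(C)=C/CC/C(C(=O)OC)=C/CC/C(C)=C/COC(C)=O
F4 | step 5 | methyl (2Z,6E,10Z,14E)-16-acetoxy-5-hydroxy-10-(methoxycarbonyl)-2,6,14-trimethyl-3-(trifluoromethylsulfonyloxy)hexadeca-2,6,10,14-tetraenoate (racemic at C5) | COC(=O)/C(C)=C(\OS(=O)(=O)C(F)(F)F)CC(O)/C(C)=C/CC/C(C(=O)OC)=C/CC/C(C)=C/COC(C)=O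
F5 | step 5 | methyl (2Z,6E,10Z,14E)-16-acetoxy-10-(methoxycarbonyl)-2,6,14-trimethyl-5-oxo-3-(trifluoromethylsulfonyloxy)hexadeca-2,6,10,14-tetraenoate | COC(=O)/C(C)=C(\OS(=O)(=O)C(F)(F)F)CC(=O)/C(C)=C/CC/C(C(=O)OC)=C/CC/C(C)=C/COC(C)=O
F6 | step 9 | methyl (2Z,5S,6E,10Z,14E)-5,16-dihydroxy-10-(methoxycarbonyl)-2,6,14-trimethyl-3-(trifluoromethylsulfonyloxy)hexadeca-2,6,10,14-tetraenoate | COC(=O)/C(C)=C(\OS(=O)(=O)C(F)(F)F)C[C@H](O)/C(C)=C/CC/C(C(=O)OC)=C/CC/C(C)=C/CO
F7 | step 9 | methyl (2Z,5S,6E,10Z,14E)-5-hydroxy-10-(methoxycarbonyl)-2,6,14-trimethyl-16-oxo-3-(trifluoromethylsulfonyloxy)hexadeca-2,6,10,14-tetraenoate | COC(=O)/C(C)=C(\OS(=O)(=O)C(F)(F)F)C[C@H](O)/C(C)=C/CC/C(C(=O)OC)=C/CC/C(C)=C/C=O
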